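**Plan**

- Numbering: arene C1–C6 (C4 carries the phenol oxygen, C3 and C5 the methoxy groups), side chain C7=C8–C9, glutarate C1'–C5' (C1' is the ester carbonyl on O9, C3' the carbinol carbon, C5' the free acid).
- Retrosynthesis: the C4 oxygen and the C5' acid are first joined as an aryl ester, giving a 14-membered dilactone; C7=C8 is then cut (ring-closing metathesis), followed by the O–C5' aryl ester, the C5' oxidation level and the C1'–O ester. This leads back to 4-vinyl-2,6-dimethoxyphenol (from sinapic acid), allyl bromide and (R)-mevalonolactone.
- Enabling feature: the C4 oxygen is para to C1–C7 and the chain ends at C5'. Esterifying one with the other gives a single ring of 14 atoms (arene path C1–C4 plus the ten-atom bridge C7–C8–C9–O–C1'–C2'–C3'–C4'–C5'–O) that should hold C7=C8 only as Z.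
- Forward order: C1' allyl ester, C5' acid, C5' aryl ester (chain joined), closure of the only ring (the 14-membered paracyclophane) by C7=C8 formation, then hydrolysis of the aryl ester to open it again.
- Stereochemistry: C3' is bought with (R)-mevalonolactone and no bond to it is made or broken; the Z alkene comes from the ring constraint in the metathesis.

Key step: step 5

Remark: the descriptor at C3' is R in the mevalonate stage and in the target but S in diester 9 and macrocycle 10, only because an aryl ester arm outranks an allylic ester arm in the sequence rules; the spatial arrangement never changes.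
Remark: vinylphenol 8 is assumed to polymerise on storage and is used at once with a trace of BHT.
Remark: H2IMes = 1,3-dimesitylimidazolidin-2-ylidene.

**Route**

Step 1
Reactants: 1 (R)-mevalonolactone; 2 allyl bromide
Product: 4 allyl (R)-mevalonate, via potassium (R)-mevalonate 3 (not isolated)
Conditions: KOH (1.0 equiv), H2O, 0 °C to rt; evaporate to dryness; then allyl bromide (1.5 equiv), Bu4NI (5 mol%), DMF, 0 °C to rt
Reagents that add atoms: potassium hydroxide, [K+].[OH-]
Why: Saponification of the δ-lactone followed by SN2 O-alkylation of the carboxylate with allyl bromide in DMF is the standard way to mevalonate esters, and since neither event touches C3' the R configuration of 1 is carried over unchanged.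

Step 2
Reactants: 4 allyl (R)-mevalonate
Product: 6 mono-allyl (R)-3-hydroxy-3-methylglutarate, via allyl (R)-3-hydroxy-3-methyl-5-oxopentanoate 5 (not isolated)
Conditions: TEMPO (0.2 equiv), PhI(OAc)2 (2.2 equiv), MeCN/H2O 1:1, 0 °C to rt
Reagents that add atoms: water, O
Why: The TEMPO/PhI(OAc)2 oxidation (oxoammonium-mediated alcohol oxidation) in wet MeCN takes the primary alcohol through aldehyde 5 and its hydrate to the acid, while the tertiary alcohol has no carbinol hydrogen and the allyl ester alkene is not attacked.

Step 3
Reactants: 7 sinapic acid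
Product: 8 4-ethenyl-2,6-dimethoxyphenol (4-vinylsyringol)
Conditions: Et3N (2 equiv), DMF, 100 °C, BHT (trace)
Reagents that add atoms: none
Why: Thermal decarboxylation of a 4-hydroxycinnamic acid: the phenolate tautomerises to a para-quinone methide that behaves as a vinylogous β-keto acid and loses CO2 with re-aromatisation, the established way from sinapic acid to 4-vinylsyringol.

Step 4
Reactants: 6 mono-allyl (R)-3-hydroxy-3-methylglutarate; 8 4-ethenyl-2,6-dimethoxyphenol
Product: 9 1-(4-ethenyl-2,6-dimethoxyphenyl) 5-(prop-2-en-1-yl) (3S)-3-hydroxy-3-methylpentanedioate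
Conditions: DCC (1.2 equiv), DMAP (0.1 equiv), CH2Cl2, 0 °C to rt, BHT (trace)
Reagents that add atoms: none
Why: Steglich esterification: DCC turns acid 6 into the O-acylisourea, DMAP relays the acyl group to the phenol, which is far more accessible than the tertiary alcohol, and the allyl ester and C3' are untouched.

Step 5
Reactants: 9 1-(4-ethenyl-2,6-dimethoxyphenyl) 5-(prop-2-en-1-yl) (3S)-3-hydroxy-3-methylpentanedioate
Product: 10 14-membered (S,Z)-paracyclophane dilactone (3,5-dimethoxy-1,4-phenylene spanned from the C4 oxygen to C1 by C(=O)-CH2-C(OH)(CH3)-CH2-C(=O)-O-CH2-CH=CH)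
Conditions: second-generation Hoveyda-Grubbs catalyst RuCl2(H2IMes)(=CH-C6H4-2-OiPr) (10 mol% in two portions), 1,4-benzoquinone (20 mol%), toluene (1 mM), 80 °C, Ar sparge
Reagents that add atoms: none
Why: Ring-closing olefin metathesis: the ruthenium benzylidene exchanges onto the unhindered allyl ester alkene, the new alkylidene adds to the styrene in a [2+2] step to give a ruthenacyclobutane, and cycloreversion releases the macrocycle while ethylene is purged. The closest known reaction type is macrocyclic ring-closing metathesis of α,ω-dienes to macrolactones and paracyclophanes with second-generation ruthenium carbenes. The one ring formed, the 14-membered paracyclophane dilactone, closes end to end between the two terminal alkenes with the new C7=C8 bond inside the ring. No stereocentre is created (C3' is a spectator and the arene, symmetric about its C1–C4 axis, adds no planar chirality); the only new stereo-element is the alkene, which should form as Z because with an E geometry C9 would be directed outward along the C1–C4 axis and the six remaining bridge atoms would be too few to return to the oxygen on C4 without prohibitive strain, so reversible metathesis should funnel material into the Z ring. The step needs Z over E and cyclisation over oligomerisation: the short bridge provides the first, while 1 mM dilution and the two methoxy groups flanking the aryl ester, which twist the acyloxy group perpendicular to the arene and carry the chain over the ring face towards C7, provide the second, and 1,4-benzoquinone suppresses ruthenium hydride isomerisation of the allyl ester.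

Step 6
Reactants: 10 14-membered (S,Z)-paracyclophane dilactone
Product: 12 (3R)-3-hydroxy-5-{[(2Z)-3-(4-hydroxy-3,5-dimethoxyphenyl)prop-2-en-1-yl]oxy}-3-methyl-5-oxopentanoic acid (target), via dilithium phenolate carboxylate salt 11 (not isolated)
Conditions: LiOH (2.1 equiv), THF/H2O 3:1, 0 °C; then 0.5 M HCl to pH 3 to 4, 0 °C
Reagents that add atoms: lithium hydroxide, [Li+].[OH-]
Why: Saponification (addition-elimination at acyl carbon) should be much faster at the aryl ester, whose 2,6-dimethoxyphenoxide is a far better leaving group than an allylic alkoxide and whose opening releases the strain of the cyclophane, and the dianion 11 then repels further hydroxide from the remaining allylic ester until the cold acidic quench.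

**Compound list**

1 | (R)-mevalonolactone, (4R)-4-hydroxy-4-methyloxan-2-one | O=C1C[C@](C)(O)CCO1 | starting material
2 | allyl bromide, 3-bromoprop-1-ene | C=CCBr | starting material
3 | potassium (R)-mevalonate, potassium (3R)-3,5-dihydroxy-3-methylpentanoate (formed in the flask) | [K+].[O-]C(=O)C[C@](C)(O)CCO | intermediate
4 | allyl (R)-mevalonate, prop-2-en-1-yl (3R)-3,5-dihydroxy-3-methylpentanoate | C=CCOC(=O)C[C@](C)(O)CCO | intermediate
5 | allyl (R)-3-hydroxy-3-methyl-5-oxopentanoate (formed in the flask) | C=CCOC(=O)C[C@](C)(O)CC=O | intermediate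
6 | mono-allyl (R)-3-hydroxy-3-methylglutarate, (3R)-3-hydroxy-3-methyl-5-oxo-5-(prop-2-en-1-yloxy)pentanoic acid | C=CCOC(=O)C[C@](C)(O)CC(=O)O | intermediate
7 | sinapic acid, (2E)-3-(4-hydroxy-3,5-dimethoxyphenyl)prop-2-enoic acid | COc1cc(/C=C/C(=O)O)cc(OC)c1O | starting material
8 | 4-ethenyl-2,6-dimethoxyphenol (4-vinylsyringol) | C=Cc1cc(OC)c(O)c(OC)c1 | intermediate
9 | 1-(4-ethenyl-2,6-dimethoxyphenyl) 5-(prop-2-en-1-yl) (3S)-3-hydroxy-3-methylpentanedioate | C=CCOC(=O)C[C@](C)(O)CC(=O)Oc1c(OC)cc(C=C)cc1OC | intermediate
10 | (5S,10Z)-5-hydroxy-14,15-dimethoxy-5-methyl-2,8-dioxabicyclo[10.2.2]hexadeca-1(14),10,12,15-tetraene-3,7-dione (14-membered Z paracyclophane dilactone) | O=C1C[C@@](C)(O)CC(=O)OC/C=C\c2cc(OC)c(O1)c(OC)c2 | intermediate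
11 | dilithium phenolate carboxylate salt of the target (formed in the flask) | [Li+].[Li+].COc1cc(/C=C\COC(=O)C[C@](C)(O)CC(=O)[O-])cc(OC)c1[O-] | intermediate
12 | (3R)-3-hydroxy-5-{[(2Z)-3-(4-hydroxy-3,5-dimethoxyphenyl)prop-2-en-1-yl]oxy}-3-methyl-5-oxopentanoic acid | COc1cc(/C=C\COC(=O)C[C@](C)(O)CC(=O)O)cc(OC)c1O | target

**Count**

Total steps: 6. Longest linear sequence: 5 steps (steps 1, 2, 4, 5, 6, from compound 1); the branch from sinapic acid adds step 3.

**Steps most likely to fail**

Step 5. Intermolecular metathesis may outrun ring closure, giving oligomers or a 28-membered head-to-tail cyclic dimer with E alkenes, if the strain of the 14-membered ring slows cyclisation. The fallback gives up metathesis and sets the Z alkene by alkyne semi-hydrogenation. It sets out from potassium salt 3 (made from 1 as in step 1), which is alkylated with propargyl bromide in DMF at rt to give prop-2-yn-1-yl (3R)-3,5-dihydroxy-3-methylpentanoate F1. TEMPO/PhI(OAc)2 in MeCN/H2O oxidises this through prop-2-yn-1-yl (3R)-3-hydroxy-3-methyl-5-oxopentanoate F2 to (3R)-3-hydroxy-3-methyl-5-oxo-5-(prop-2-yn-1-yloxy)pentanoic acid F3. 2,6-Dimethoxyphenol is iodinated para to the hydroxyl with N-iodosuccinimide in MeCN at 0 °C to give 4-iodo-2,6-dimethoxyphenol F4. Sonogashira coupling of F3 with F4 (PdCl2(PPh3)2, CuI, Et3N in excess, THF, rt) should give (3R)-3-hydroxy-5-{[3-(4-hydroxy-3,5-dimethoxyphenyl)prop-2-yn-1-yl]oxy}-3-methyl-5-oxopentanoic acid F5. Syn addition of hydrogen over Lindlar catalyst (Pd on CaCO3 poisoned with Pb(OAc)2, quinoline, H2, EtOAc, rt) then gives the Z alkene and returns to the route at target 12.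

Step 6. Hydroxide may also attack the allylic ester, the phenolate may expel the carboxylate through a vinylogous quinone methide, or the freed carboxylate may scramble the two glutarate arms through the cyclic anhydride and erode the configuration at C3'. The fallback replaces hydroxide by enzymatic hydrolysis at neutral pH, where the phenol stays protonated. It sets out from 10: porcine liver esterase in KH2PO4/K2HPO4 buffer (pH 7) with 10% acetone at 25 °C should cleave the activated aryl ester and return directly to target 12. This fallback makes no new compound (F0).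

Step 4. Slow acylation of the hindered 2,6-dimethoxyphenol may let the activated β-hydroxy acid rearrange to the N-acylurea, dehydrate or acylate its own tertiary alcohol, while the vinylphenol polymerises. The fallback masks the tertiary alcohol before activation. It sets out from 6: TESOTf (2.2 equiv) and 2,6-lutidine in CH2Cl2 at −78 to 0 °C give prop-2-en-1-yl triethylsilyl (3S)-3-methyl-3-(triethylsilyloxy)pentanedioate F6. Its silyl ester is hydrolysed on aqueous work-up to (3R)-3-methyl-5-oxo-5-(prop-2-en-1-yloxy)-3-(triethylsilyloxy)pentanoic acid F7. This acid tolerates longer or more forcing DCC/DMAP coupling with 8 and should give 1-(4-ethenyl-2,6-dimethoxyphenyl) 5-(prop-2-en-1-yl) (3S)-3-methyl-3-(triethylsilyloxy)pentanedioate F8. HF·pyridine in THF at 0 °C removes the silyl ether and returns to the route at compound 9.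

**Further compounds**

F1 | step 5 | prop-2-yn-1-yl (3R)-3,5-dihydroxy-3-methylpentanoate | C#CCOC(=O)C[C@](C)(O)CCO
F2 | step 5 | prop-2-yn-1-yl (3R)-3-hydroxy-3-methyl-5-oxopentanoate | C#CCOC(=O)C[C@](C)(O)CC=O
F3 | step 5 | (3R)-3-hydroxy-3-methyl-5-oxo-5-(prop-2-yn-1-yloxy)pentanoic acid | C#CCOC(=O)C[C@](C)(O)CC(=O)O
F4 | step 5 | 4-iodo-2,6-dimethoxyphenol | COc1cc(I)cc(OC)c1O
F5 | step 5 | (3R)-3-hydroxy-5-{[3-(4-hydroxy-3,5-dimethoxyphenyl)prop-2-yn-1-yl]oxy}-3-methyl-5-oxopentanoic acid | COc1cc(C#CCOC(=O)C[C@](C)(O)CC(=O)O)cc(OC)c1O
F0 | step 6 | none | none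
F6 | step 4 | prop-2-en-1-yl triethylsilyl (3S)-3-methyl-3-(triethylsilyloxy)pentanedioate | C=CCOC(=O)C[C@](C)(O[Si](CC)(CC)CC)CC(=O)O[Si](CC)(CC)CC
F7 | step 4 | (3R)-3-methyl-5-oxo-5-(prop-2-en-1-yloxy)-3-(triethylsilyloxy)pentanoic acid | C=CCOC(=O)C[C@](C)(O[Si](CC)(CC)CC)CC(=O)O
F8 | step 4 | 1-(4-ethenyl-2,6-dimethoxyphenyl) 5-(prop-2-en-1-yl) (3S)-3-methyl-3-(triethylsilyloxy)pentanedioate | C=CCOC(=O)C[C@](C)(O[Si](CC)(CC)CC)CC(=O)Oc1c(OC)cc(C=C)cc1OC
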